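**Retrosynthetic overview**

1. Thielavin Z8 (30) is cut at its two aryl ester C(=O)–O bonds into ring A phenol 17 and the B–C acid 26; 26 in turn comes from ring C acid 23 and ring B phenol 21, whose aldehyde stands in for the ring B carboxyl.
2. Rings B and C are the ring A resorcinol carrying one extra carbon at its lone C–H, so 17, 21 and 23 are all drawn from a single phenol, 15; ortho-formylation supplies the extra carbon.
3. Feature on which the plan rests: ring A is a pentasubstituted resorcinol (ester oxygen on C1 between the C2 and C6 methyls, free OH on C3 beside C4–H, methyls on C2, C5, C6) whose two oxygens must be distinguished. The same distinction recurs in ring B (C4–O acylated, C2–O beside the carboxyl).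
4. Key disconnection: ring A bonds C2–C3, C1–C6 and C3–C4, formed by benzannulation of 2,3-dimethylcyclobutenone 5 (from but-2-yne and dichloroketene) with siloxypropyne 10 (from propyne). The C3 oxygen arrives as the free OH from the ketene carbonyl, the C1 oxygen as the silyl ether from the ynol ether.
5. Ring order: the cyclobutenone ring (step 1), then the one benzene ring of 15 (step 4), which is used three times as rings A, B and C; no other ring is formed.

Key step: step 4

Remark: the target has no stereocentre; the only stereogenic atom on the route is the quaternary carbon of the transient adduct 12 (racemic, lost on ring opening). TIPS = Si(iPr)3, Bn = benzyl.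

**Route**

Step 1
Reactants: 1 but-2-yne; 2 trichloroacetyl chloride
Product: 4 4,4-dichloro-2,3-dimethylcyclobut-2-en-1-one, via dichloroketene 3 (not isolated)
Conditions: Zn–Cu couple, Et2O–DME, 0 °C → rt (cold condenser, excess 1)
Reagents that add atoms: none
Why: Zinc dechlorination of 2 gives dichloroketene, which undergoes the established ketene–alkyne [2+2] cycloaddition with the symmetrical alkyne, so no regiochemical question arises.

Step 2
Reactants: 4 4,4-dichloro-2,3-dimethylcyclobut-2-en-1-one
Product: 5 2,3-dimethylcyclobut-2-en-1-one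
Conditions: Zn dust, AcOH, TMEDA, EtOH, 0 °C → rt; careful distillation
Reagents that add atoms: none
Why: Zinc/acetic acid reductive dechlorination through the zinc enolate, buffered by TMEDA so that the strained enone is not opened, is the standard passage from 4,4-dichlorocyclobutenones to the parent cyclobutenones.

Step 3
Reactants: 6 propyne; 7 triisopropylsilyl trifluoromethanesulfonate (TIPSOTf)
Product: 10 triisopropyl(prop-1-yn-1-yloxy)silane, via propynyllithium 8 (not isolated), via lithium propynolate 9 (not isolated)
Conditions: n-BuLi, THF, −78 °C; then t-BuOOLi (from t-BuOOH + LiN(SiMe3)2, THF, −78 °C), −78 → 0 °C; then 7, −78 → 0 °C; distillation or short neutral alumina plug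
Reagents that add atoms: tert-butyl hydroperoxide, CC(C)(C)OO
Why: Oxidation of a lithium acetylide by lithium tert-butyl peroxide (Julia-type ynolate synthesis) gives the ynolate, which the bulky silyl triflate captures on oxygen and not on carbon.

Step 4
Reactants: 5 2,3-dimethylcyclobut-2-en-1-one; 10 triisopropyl(prop-1-yn-1-yloxy)silane
Product: 15 2,4,5-trimethyl-3-(triisopropylsilyloxy)phenol, via vinylketene 11 (not isolated), via vinylcyclobutenone adduct 12 (not isolated), via dienylketene 13 (not isolated), via cyclohexadienone tautomer 14 (not isolated)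
Conditions: toluene (about 0.5 M), 80 °C, then 110 °C, sealed vessel, 1.2 equiv of 10
Reagents that add atoms: none
Why: Heating opens 5 by 4π electrocyclic cleavage of its C1–C4 bond to vinylketene 11, whose carbonyl carbon is attacked by the methyl-bearing, nucleophilic carbon of the ynol ether in a polarised ketene–alkyne [2+2] cycloaddition to give 4-vinylcyclobutenone 12, which opens again (4π) to dienylketene 13, closes to cyclohexadienone 14 and enolises to phenol 15. This is the Danheiser benzannulation, known for cyclobutenones with trialkylsilyloxyalkynes as a route to resorcinol monosilyl ethers. The benzene ring is closed in two stages: ring A bonds C2–C3 and C1–C6 in the [2+2] (four-membered closure), then C3–C4 by thermal disrotatory 6π electrocyclisation of the (3E)-dienylketene, a six-membered closure made irreversible by enolisation. No stereocentre remains, since the quaternary carbon of 12 is racemic and is destroyed on ring opening, and a dienylketene of the wrong geometry can return through 12. The selectivity required is regiochemical, and the donor oxygen of 10 secures it by making the C-methyl carbon the nucleophile, so that the ketene carbonyl carbon becomes C3 (free OH beside the ring C–H) and the silyloxy carbon becomes C1 (between two methyls, meta to the new hydroxyl). The triisopropylsilyl group is large enough to stay on oxygen at these temperatures, and the slight excess of 10 limits acylation of the product phenol by 11.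

Step 5
Reactants: 15 2,4,5-trimethyl-3-(triisopropylsilyloxy)phenol
Product: 16 1-(benzyloxy)-2,4,5-trimethyl-3-(triisopropylsilyloxy)benzene
Conditions: BnBr, K2CO3, DMF, rt
Reagents that add atoms: benzyl bromide, BrCc1ccccc1
Why: Williamson etherification of the only free phenoxide, while the silyl ether shielded by two ortho methyls is untouched by K2CO3 at room temperature.

Step 6
Reactants: 16 1-(benzyloxy)-2,4,5-trimethyl-3-(triisopropylsilyloxy)benzene
Product: 17 3-(benzyloxy)-2,5,6-trimethylphenol
Conditions: Bu4NF, AcOH (1 equiv), THF, 0 °C → rt, under argon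
Reagents that add atoms: none
Why: Fluoride-induced cleavage of the aryl silyl ether (Si–F bond formation, phenoxide leaving group) under acetic acid buffering, to which the benzyl ether is inert.

Step 7
Reactants: 15 2,4,5-trimethyl-3-(triisopropylsilyloxy)phenol
Product: 19 2-hydroxy-3,5,6-trimethyl-4-(triisopropylsilyloxy)benzaldehyde, via hydroxymethylphenol 18 (not isolated)
Conditions: MgCl2, Et3N, (CH2O)n, MeCN, reflux; 1 M HCl work-up
Reagents that add atoms: paraformaldehyde (as formaldehyde), C=O
Why: Magnesium-mediated ortho-formylation of a phenol (Casnati–Skattebøl conditions), in which the magnesium phenoxide delivers formaldehyde to the single free ortho carbon and the benzylic alkoxide 18 is oxidised by a second formaldehyde in an Oppenauer-type hydride transfer.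

Step 8
Reactants: 19 2-hydroxy-3,5,6-trimethyl-4-(triisopropylsilyloxy)benzaldehyde
Product: 20 2-(benzyloxy)-3,5,6-trimethyl-4-(triisopropylsilyloxy)benzaldehyde
Conditions: BnBr, K2CO3, Bu4NI (cat.), acetone, reflux
Reagents that add atoms: benzyl bromide, BrCc1ccccc1
Why: Williamson etherification of the chelated but acidic ortho-formyl phenol under mild carbonate/acetone conditions with iodide catalysis, chosen so that the para silyl ether, shielded by two methyls, is retained.

Step 9
Reactants: 20 2-(benzyloxy)-3,5,6-trimethyl-4-(triisopropylsilyloxy)benzaldehyde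
Product: 21 2-(benzyloxy)-4-hydroxy-3,5,6-trimethylbenzaldehyde
Conditions: Bu4NF, AcOH (1 equiv), THF, 0 °C
Reagents that add atoms: none
Why: Fluoride desilylation is fast here because the para-formyl phenoxide is a good leaving group, and the buffered medium leaves the aldehyde and the benzyl ether alone.

Step 10
Reactants: 21 2-(benzyloxy)-4-hydroxy-3,5,6-trimethylbenzaldehyde
Product: 22 2,4-bis(benzyloxy)-3,5,6-trimethylbenzaldehyde
Conditions: BnBr, K2CO3, DMF, rt → 50 °C
Reagents that add atoms: benzyl bromide, BrCc1ccccc1
Why: Williamson etherification of the acidic para-formyl phenoxide, which has no competing nucleophilic site.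

Step 11
Reactants: 22 2,4-bis(benzyloxy)-3,5,6-trimethylbenzaldehyde
Product: 23 2,4-bis(benzyloxy)-3,5,6-trimethylbenzoic acid
Conditions: NaClO2, NaH2PO4, 2-methylbut-2-ene, t-BuOH–THF–H2O, rt
Reagents that add atoms: sodium chlorite, [Na+].[O-]Cl=O
Why: Pinnick oxidation tolerates benzyl ethers, the fully substituted ring offers no site for chlorination, and 2-methylbut-2-ene scavenges the hypochlorous acid.

Step 12
Reactants: 23 2,4-bis(benzyloxy)-3,5,6-trimethylbenzoic acid; 21 2-(benzyloxy)-4-hydroxy-3,5,6-trimethylbenzaldehyde
Product: 25 3-(benzyloxy)-4-formyl-2,5,6-trimethylphenyl 2,4-bis(benzyloxy)-3,5,6-trimethylbenzoate, via mixed trifluoroacetic anhydride 24 (not isolated)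
Conditions: (CF3CO)2O, toluene, rt
Reagents that add atoms: none
Why: Trifluoroacetic anhydride esterification as used for depsides, in which the hindered electron-rich acid forms mixed anhydride 24 that ionises to an acylium ion captured by the phenol oxygen, while the fully substituted ring of 21 excludes Friedel–Crafts C-acylation.

Step 13
Reactants: 25 3-(benzyloxy)-4-formyl-2,5,6-trimethylphenyl 2,4-bis(benzyloxy)-3,5,6-trimethylbenzoate
Product: 26 2-(benzyloxy)-4-{[2,4-bis(benzyloxy)-3,5,6-trimethylbenzoyl]oxy}-3,5,6-trimethylbenzoic acid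
Conditions: NaClO2, NaH2PO4, 2-methylbut-2-ene, t-BuOH–THF–H2O, rt
Reagents that add atoms: sodium chlorite, [Na+].[O-]Cl=O
Why: Pinnick oxidation unmasks the ring B carboxyl from the aldehyde at about pH 4 without touching the aryl ester or the benzyl ethers.

Step 14
Reactants: 26 2-(benzyloxy)-4-{[2,4-bis(benzyloxy)-3,5,6-trimethylbenzoyl]oxy}-3,5,6-trimethylbenzoic acid; 17 3-(benzyloxy)-2,5,6-trimethylphenol
Product: 29 3-(benzyloxy)-2,5,6-trimethylphenyl 2-(benzyloxy)-4-{[2,4-bis(benzyloxy)-3,5,6-trimethylbenzoyl]oxy}-3,5,6-trimethylbenzoate, via acid chloride 27 (not isolated), via sodium phenoxide 28 (not isolated)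
Conditions: 26, (COCl)2, DMF (cat.), CH2Cl2, 0 °C → rt, evaporate; 17, NaH, THF, 0 °C; combine, 0 °C → rt
Reagents that add atoms: none
Why: Acyl chloride formation followed by O-acylation of a pre-formed phenoxide (anhydrous Schotten–Baumann-type esterification) joins the two di-ortho-substituted partners, the anionic oxygen reacting faster than the free ring carbon C4 and the existing hindered aryl ester resisting exchange.

Step 15
Reactants: 29 3-(benzyloxy)-2,5,6-trimethylphenyl 2-(benzyloxy)-4-{[2,4-bis(benzyloxy)-3,5,6-trimethylbenzoyl]oxy}-3,5,6-trimethylbenzoate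
Product: 30 Thielavin Z8
Conditions: H2 (1 atm), 10% Pd/C, EtOAc–THF, rt
Reagents that add atoms: none
Why: Catalytic hydrogenolysis of the four aryl benzyl ethers over Pd/C leaves both aryl esters intact and should release the free tridepside.

**Compound list**

1 | but-2-yne | CC#CC | starting material
2 | trichloroacetyl chloride | O=C(Cl)C(Cl)(Cl)Cl | starting material
3 | dichloroketene | O=C=C(Cl)Cl | intermediate (not isolated)
4 | 4,4-dichloro-2,3-dimethylcyclobut-2-en-1-one | CC1=C(C)C(Cl)(Cl)C1=O | intermediate
5 | 2,3-dimethylcyclobut-2-en-1-one | CC1=C(C)CC1=O | intermediate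
6 | propyne | CC#C | starting material
7 | triisopropylsilyl trifluoromethanesulfonate | CC(C)[Si](OS(=O)(=O)C(F)(F)F)(C(C)C)C(C)C | starting material
8 | propynyllithium | [Li]C#CC | intermediate (not isolated)
9 | lithium prop-1-yn-1-olate | CC#C[O-].[Li+] | intermediate (not isolated)
10 | triisopropyl(prop-1-yn-1-yloxy)silane | CC#CO[Si](C(C)C)(C(C)C)C(C)C | intermediate
11 | 2,3-dimethylbuta-1,3-dien-1-one (vinylketene) | O=C=C(C)C(C)=C | intermediate (not isolated)
12 | 2,4-dimethyl-4-(prop-1-en-2-yl)-3-(triisopropylsilyloxy)cyclobut-2-en-1-one, racemic | CC1=C(O[Si](C(C)C)(C(C)C)C(C)C)C(C)(C(C)=C)C1=O | intermediate (not isolated)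
13 | (3E)-2,4,5-trimethyl-3-(triisopropylsilyloxy)hexa-1,3,5-trien-1-one (dienylketene) | O=C=C(C)/C(O[Si](C(C)C)(C(C)C)C(C)C)=C(/C)C(C)=C | intermediate (not isolated)
14 | 2,4,5-trimethyl-3-(triisopropylsilyloxy)cyclohexa-2,4-dien-1-one | O=C1CC(C)=C(C)C(O[Si](C(C)C)(C(C)C)C(C)C)=C1C | intermediate (not isolated)
15 | 2,4,5-trimethyl-3-(triisopropylsilyloxy)phenol | Cc1cc(O)c(C)c(O[Si](C(C)C)(C(C)C)C(C)C)c1C | intermediate
16 | 1-(benzyloxy)-2,4,5-trimethyl-3-(triisopropylsilyloxy)benzene | Cc1cc(OCc2ccccc2)c(C)c(O[Si](C(C)C)(C(C)C)C(C)C)c1C | intermediate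
17 | 3-(benzyloxy)-2,5,6-trimethylphenol | Cc1cc(OCc2ccccc2)c(C)c(O)c1C | intermediate
18 | 2-(hydroxymethyl)-3,4,6-trimethyl-5-(triisopropylsilyloxy)phenol (present as its magnesium salt) | OCc1c(O)c(C)c(O[Si](C(C)C)(C(C)C)C(C)C)c(C)c1C | intermediate (not isolated)
19 | 2-hydroxy-3,5,6-trimethyl-4-(triisopropylsilyloxy)benzaldehyde | O=Cc1c(O)c(C)c(O[Si](C(C)C)(C(C)C)C(C)C)c(C)c1C | intermediate
20 | 2-(benzyloxy)-3,5,6-trimethyl-4-(triisopropylsilyloxy)benzaldehyde | O=Cc1c(OCc2ccccc2)c(C)c(O[Si](C(C)C)(C(C)C)C(C)C)c(C)c1C | intermediate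
21 | 2-(benzyloxy)-4-hydroxy-3,5,6-trimethylbenzaldehyde | O=Cc1c(OCc2ccccc2)c(C)c(O)c(C)c1C | intermediate
22 | 2,4-bis(benzyloxy)-3,5,6-trimethylbenzaldehyde | O=Cc1c(OCc2ccccc2)c(C)c(OCc2ccccc2)c(C)c1C | intermediate
23 | 2,4-bis(benzyloxy)-3,5,6-trimethylbenzoic acid | OC(=O)c1c(OCc2ccccc2)c(C)c(OCc2ccccc2)c(C)c1C | intermediate
24 | 2,4-bis(benzyloxy)-3,5,6-trimethylbenzoic trifluoroacetic anhydride | O=C(OC(=O)C(F)(F)F)c1c(OCc2ccccc2)c(C)c(OCc2ccccc2)c(C)c1C | intermediate (not isolated)
25 | 3-(benzyloxy)-4-formyl-2,5,6-trimethylphenyl 2,4-bis(benzyloxy)-3,5,6-trimethylbenzoate | O=Cc1c(OCc2ccccc2)c(C)c(OC(=O)c2c(OCc3ccccc3)c(C)c(OCc3ccccc3)c(C)c2C)c(C)c1C | intermediate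
26 | 2-(benzyloxy)-4-{[2,4-bis(benzyloxy)-3,5,6-trimethylbenzoyl]oxy}-3,5,6-trimethylbenzoic acid | OC(=O)c1c(OCc2ccccc2)c(C)c(OC(=O)c2c(OCc3ccccc3)c(C)c(OCc3ccccc3)c(C)c2C)c(C)c1C | intermediate
27 | 2-(benzyloxy)-4-{[2,4-bis(benzyloxy)-3,5,6-trimethylbenzoyl]oxy}-3,5,6-trimethylbenzoyl chloride | O=C(Cl)c1c(OCc2ccccc2)c(C)c(OC(=O)c2c(OCc3ccccc3)c(C)c(OCc3ccccc3)c(C)c2C)c(C)c1C | intermediate (not isolated)
28 | sodium 3-(benzyloxy)-2,5,6-trimethylphenoxide | Cc1cc(OCc2ccccc2)c(C)c([O-])c1C.[Na+] | intermediate (not isolated)
29 | 3-(benzyloxy)-2,5,6-trimethylphenyl 2-(benzyloxy)-4-{[2,4-bis(benzyloxy)-3,5,6-trimethylbenzoyl]oxy}-3,5,6-trimethylbenzoate | Cc1cc(OCc2ccccc2)c(C)c(OC(=O)c2c(OCc3ccccc3)c(C)c(OC(=O)c3c(OCc4ccccc4)c(C)c(OCc4ccccc4)c(C)c3C)c(C)c2C)c1C | intermediate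
30 | Thielavin Z8, 3-hydroxy-2,5,6-trimethylphenyl 4-[(2,4-dihydroxy-3,5,6-trimethylbenzoyl)oxy]-2-hydroxy-3,5,6-trimethylbenzoate | Cc1cc(O)c(C)c(OC(=O)c2c(C)c(C)c(OC(=O)c3c(C)c(C)c(O)c(C)c3O)c(C)c2O)c1C | target

**Step count**

Total steps: 15. Longest linear sequence: 12 steps (1, 2, 4, 7, 8, 9, 10, 11, 12, 13, 14, 15, from but-2-yne through ring C to the target).

**Steps most likely to fail**

Step 4 (key benzannulation). At the temperature needed to open the cyclobutenone, the siloxyalkyne may isomerise thermally to a silylketene, the vinylketene may react with itself or acylate the product phenol, and the volatile cyclobutenone may be lost before it reacts. The fallback makes the same vinylketene 11 at room temperature by a photochemical Wolff rearrangement (the diazo ketone form of the aromatic annulation). It sets out from siloxyalkyne 10 and returns at phenol 15. Commercial 2-methylpent-1-en-3-one would be deprotonated with LiN(SiMe3)2 at −78 °C and acylated with 2,2,2-trifluoroethyl trifluoroacetate to give 1,1,1-trifluoro-3,5-dimethylhex-5-ene-2,4-dione F1. Detrifluoroacetylative diazo transfer (MsN3, Et3N, H2O, MeCN) would then give 2-diazo-4-methylpent-4-en-3-one F2. Irradiation of F2 with 10 (medium-pressure mercury lamp, CH2Cl2, rt) should give adduct 12 by migration of the isopropenyl group and [2+2] capture, and brief heating in toluene at 80–110 °C after the alkyne is consumed should complete the change to 15.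

Step 14 (last esterification). O-acylation of a di-ortho-methyl phenoxide by a di-ortho-substituted aroyl chloride may be slow enough for C-acylation at the free ring A carbon C4 or acyl transfer from the existing B–C ester to compete. The fallback blocks C4 and uses the acylium method of step 12. It sets out from phenol 17 and acid 26 and returns at the target 30. Bromination of 17 with N-bromosuccinimide (MeCN, 0 °C) at the only free ring position should give 3-(benzyloxy)-4-bromo-2,5,6-trimethylphenol F3. Esterification of F3 with 26 by (CF3CO)2O in toluene should give 3-(benzyloxy)-4-bromo-2,5,6-trimethylphenyl 2-(benzyloxy)-4-{[2,4-bis(benzyloxy)-3,5,6-trimethylbenzoyl]oxy}-3,5,6-trimethylbenzoate F4. Hydrogenation of F4 (H2, Pd/C, Et3N, EtOAc–THF) would remove the bromine and the four benzyl groups in one operation to give 30.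

Step 3 (siloxyalkyne). Handling gaseous propyne, incomplete oxygen transfer from the peroxide to the acetylide, and competing C-silylation or hydrolysis of the ynol ether on isolation may erode the supply of 10. The fallback makes the ynolate by the dibromo ester route (Shindo ynolate synthesis). It sets out from silyl triflate 7, the only numbered compound it consumes, and returns at ynolate 9 and hence at 10. Commercial ethyl 2-bromopropanoate would be brominated through its lithium enolate (LiN(iPr)2, THF, −78 °C, then BrCF2CF2Br) to ethyl 2,2-dibromopropanoate F5. Treatment of F5 with t-BuLi (4 equiv, THF, −78 → 0 °C) should give 9 by double bromine–lithium exchange and loss of ethoxide, and 9 is then silylated with 7 as in step 3.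

**Further compounds**

F1 | step 4 | 1,1,1-trifluoro-3,5-dimethylhex-5-ene-2,4-dione | C=C(C)C(=O)C(C)C(=O)C(F)(F)F
F2 | step 4 | 2-diazo-4-methylpent-4-en-3-one | CC(=[N+]=[N-])C(=O)C(C)=C
F3 | step 14 | 3-(benzyloxy)-4-bromo-2,5,6-trimethylphenol | Cc1c(Br)c(OCc2ccccc2)c(C)c(O)c1C
F4 | step 14 | 3-(benzyloxy)-4-bromo-2,5,6-trimethylphenyl 2-(benzyloxy)-4-{[2,4-bis(benzyloxy)-3,5,6-trimethylbenzoyl]oxy}-3,5,6-trimethylbenzoate | Cc1c(Br)c(OCc2ccccc2)c(C)c(OC(=O)c2c(OCc3ccccc3)c(C)c(OC(=O)c3c(OCc4ccccc4)c(C)c(OCc4ccccc4)c(C)c3C)c(C)c2C)c1C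
F5 | step 3 | ethyl 2,2-dibromopropanoate | CCOC(=O)C(C)(Br)Br
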